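All runs were computed for substances that don't exist; scatter was added.

Early in Saturday's run the substrate goes faster than the target appears: 18.0% of it has gone at 0.250 h, but the target stands at 9%. I start from that gap to rank these flasks.

| flask | substrate | free catalyst | remark | time |
|---|---|---|---|---|
| Saturday's | 16 mM | 0.17 mM | run made earlier |  |
| epsilon | 30 mM | 0.50 mM |  | 8.0 h |
| gamma | 5.0 mM | 0.30 mM |  | 8.0 h |
| theta | 15 mM | 0.17 mM |  | 8.0 h |
| eta | 5.0 mM | 0.17 mM |  | 8.0 h |
| alpha | 8.0 mM | 0.50 mM |  | 8.0 h |
| delta | 15 mM | 0.60 mM |  | 8.0 h |

- Saturday's (time / h: target / %, substrate / %): 0.250: 9, 82; 0.417: 18, 69; 0.833: 27, 50; 1.33: 37, 37; 3.00: 54, 14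

(each reading ± 2 percentage points)

- what was read earlier has a scatter of 2 percentage points, one standard deviation
- no earlier run changes the charge of free catalyst; that part of a forecast is a guess

- ranking by amount of target, in percent of the substrate charged, from high to low, at 8.0 h (epsilon / gamma / theta / eta / alpha / delta)
- the same order at 2.5 d (epsilon / gamma / theta / eta / alpha / delta)
- the amount of target, in percent of the substrate charged of the flask you put first, at 8.0 h
- the amount of target, in percent of the substrate charged of the flask you put last, at 8.0 h

Free catalyst is the reagent charged in the smaller amount, 0.17 mM against 16 mM of substrate on Saturday. I assume that making target doesn't use it up, so that its charge stands throughout; no reading shows this. Substrate then leaves by two ways: through the free catalyst to target, and by a way that needs no catalyst. If both go in proportion to the substrate, the substrate cancels from their ratio. The selectivity, target made per substrate used, then depends on the charge of free catalyst. No earlier run changes that charge, so this dependence is a guess.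

The first readings give selectivities of 0.500, 0.581 and 0.540. I take the last, which lies between the other two and is read at 0.833 h, with a scatter that carries over:

half-share charge = charge × (part not target) / (part target) = 0.17 mM × 0.460 / 0.540 = 0.145 mM

This is the charge of free catalyst at which the two ways carry equal flows. As long as the charge stands and both ways go in proportion to the substrate, the rule is:

selectivity = charge / (charge + half-share charge)

Theta and eta carry the lowest charge, 0.17 mM, the same as Saturday's. Also, 8.0 h is ten times the 0.833 h at which Saturday's substrate stood at 50%. So I take the selectivity as the yield at 8.0 h:

delta: 80.6%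
alpha and epsilon: 77.5%
gamma: 67.4%
theta and eta: 54.0%

My reckoning puts delta first; flasks of equal charge get the same number from it, so it doesn't rank alpha against epsilon or theta against eta.

The forecast differs. It sees “a catalysed first-order path to target competing with an uncatalysed side loss that is second-order in substrate”, and it gives alpha > gamma > delta > eta > epsilon > theta at 8.0 h and alpha > gamma > delta > eta > epsilon > theta at 2.5 d, with 92% for its first flask and 70% for its last.

    substrate + free catalyst → free catalyst + target (k = 51.0 M⁻¹ min⁻¹)
    substrate → side product (k = 0.00460 min⁻¹)
    2 substrate → self-condensation product (k = 0.0280 M⁻¹ min⁻¹)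
    free catalyst + target → spent catalyst (k = 0.610 M⁻¹ min⁻¹)

The flasks give delta > alpha > epsilon > gamma > eta > theta at 8.0 h and delta > alpha > epsilon > gamma > eta > theta at 2.5 d. Delta stands first at 80.1% against my 80.6%, and theta last at 56.2% against my 54.0%. At 8.00 h delta holds 3.55% of its charged catalyst as free catalyst and 96.5% as spent catalyst, so the standing charge I assumed does not last in delta. The half-share charge goes once more to a neighbour, the same flask as delta but charged with 0.24 mM of free catalyst: the rule gives 62.3%, and that flask holds 64.2% of target at 8.00 h.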